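The readings come from a simulation for an exercise.

Percent of the starting complex charged is the wrong unit for this flask, so turn it into mM of ligand before you fit anything.

the same everywhere: incoming ligand 19.2 mM
- red: starting complex 16 mM; leaving ligand 32 mM; the very flask that is asked about, followed so far
- green: starting complex 8 mM; leaving ligand 32 mM; run made earlier
- flask: starting complex 16 mM; leaving ligand 32.0 mM; time 6.0 min

- red (time / min: complex with two exchanged / %, starting complex / %): 0.250: 5.3, 75.5; 0.667: 12.7, 54.9; 1.50: 16.7, 41.1; 4.00: 14.2, 31.4
- green (time / min: complex with two exchanged / %, starting complex / %): 0.500: 13.7, 56.5; 1.00: 22.3, 38.9; 2.50: 28.5, 21.0; 6.00: 23.5, 14.5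

(readings scatter by 0.5 percentage points)

- additions leave the volume as it is

- epsilon: at 6.0 min add incoming ligand, 50.0% of the amount charged, then wait 6.0 min
- eta: at 6.0 min take out 90% of the leaving ligand then present, then wait 6.0 min
- delta: change nothing and wait 6.0 min more
- beta: at 6.0 min add starting complex, 50.0% of the amount charged, then wait 6.0 min

1. complex with two exchanged, in percent of the starting complex first charged, at 6.0 min
2. which option adds most complex with two exchanged ("none" when 2 percentage points or less is all one gets) (epsilon / eta / delta / beta / none)
3. complex with two exchanged present, in percent of the starting complex first charged, after eta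
4. complex with two exchanged present, in percent of the starting complex first charged, after beta

I assume each exchange takes up one incoming ligand and releases one leaving ligand. So I write the balance of incoming ligand, the limiting reagent in red. A full double exchange in red needs 32.0 mM, and 19.2 mM was charged. I assume that whatever left the starting complex took one ligand, and that complex with two exchanged took a second. Used ligand is then the lost share of starting complex plus the share of complex with two exchanged, times the charge.

Now read the red table down. At 0.250 min the balance gives 4.77 mM used, so [leaving ligand]/[incoming ligand] is 2.55. At 1.50 min complex with two exchanged reads 16.7%, its highest reading. At 4.00 min used ligand is 13.2 mM. That leaves [incoming ligand] at 5.95 mM and [leaving ligand] at 45.2 mM. The ratio, read from these scattered readings, is 7.60. Call this [leaving ligand]/[incoming ligand] the ligand quotient.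

Set the last green row beside it. Green used 8.72 mM by 6.00 min, so its quotient then is 3.89. Green reads 23.5% of complex with two exchanged, red 14.2%.

The options are then moves of the quotient. Red was last read at 4.00 min, so I take that state as a stand-in for the moment of action. From it, eta gives a quotient of 0.760 and epsilon one of 2.91. Beta adds starting complex, a new taker of incoming ligand. So I would choose eta.

The forecast differs from me on the choice. It says 12.3% (11.2% to 13.4%) and picks epsilon, with 13% after eta and 8% after beta. Its ground for eta: “Removing leaving ligand helps briefly, then ligand runs out”.

The flask gives 11.9% at 6.0 min. The best option is eta, which adds 7.4 percentage points, while epsilon adds 4.6 points. After eta stand 19.3%, after beta 6.05%.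

    complex with one exchanged → side product (k = 0.00206 s⁻¹)
    starting complex + incoming ligand ⇌ leaving ligand + complex with one exchanged (K = 10.3, k = 1.19 M⁻¹ s⁻¹)
    complex with one exchanged + incoming ligand ⇌ leaving ligand + complex with two exchanged (K = 2.64, k = 2.00 M⁻¹ s⁻¹)

In this flask the quotient is 7.75 at 6.00 min, against 7.60 read at 4.00 min. The return of leaving ligand and complex with two exchanged to complex with one exchanged and incoming ligand is the largest single effect proven, though not the main reason. With it struck out, the flask holds 48.3% of complex with two exchanged at 6.0 min, in place of 11.9%. The same flask charged with 77 mM of incoming ligand has a quotient of 1.08 at 6.00 min and holds 56.1% of complex with two exchanged.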